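The route rests on disconnecting the C5–C6 bond common to the cyclohexane ring and the oxirane of the 5,6-epoxy end group: C6, a quaternary oxirane carbon carrying the side chain, is read as the α-carbon of a glycidic ester and C5 as a methyl ketone. An open-chain 5-silyloxy-7-oxo-2,2-dichloro ester is treated with SmI2; the samarium α-chloro enolate formed regiospecifically adds to the ketone (Reformatsky) and the chlorohydrin alkoxide closes the oxirane (Darzens). One operation should thus give the carbocycle, the epoxide and both quaternary stereocentres, steered by the C3 silyloxy group. Stille and Julia–Kocienski couplings then join this end group to a bromo-ylidenebutenolide and an acetylenic sulfone.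

Key step: step 6

Remark: C1–C8 are the carotenoid locants of the epoxy end group (C1 = CMe2, C3 = CH–O, C5 = C(Me)–O, C6 = oxirane carbon bearing C7=C8); TBS = tert-butyldimethylsilyl.
Assumption: (4R,6R)-actinol 23 is taken as a purchasable chiral building block (bulk intermediate of zeaxanthin manufacture).

Step 1
Reactants: 1 methyl 3,3-dimethylpent-4-enoate
Product: 2 methyl 3,3-dimethyl-5-oxopentanoate
Conditions: PdCl2(PhCN)2 (10 mol%), CuCl2·2H2O (10 mol%), AgNO2 (5 mol%), O2 (1 atm), t-BuOH/MeNO2 15:1, rt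
Reagents that add atoms: dioxygen O=O
Why: Nitrite-modified, aldehyde-selective Wacker oxidation; the quaternary allylic carbon blocks attack at the internal alkene carbon, so the anti-Markovnikov aldehyde should dominate.

Step 2
Reactants: 2 methyl 3,3-dimethyl-5-oxopentanoate; 3 tributyl(2-methylallyl)stannane
Product: 4 methyl (5R)-5-hydroxy-3,3,7-trimethyloct-7-enoate
Conditions: (R)-BINOL (20 mol%), Ti(Oi-Pr)4 (10 mol%), 4 Å MS, CH2Cl2, −20 °C; aq NaHCO3
Reagents that add atoms: none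
Why: Keck catalytic asymmetric methallylation; the (R)-BINOL–titanium Lewis acid should direct the methallyl group to the Re face of the aldehyde, which sets the future C3 carbinol centre (5R in 4).

Step 3
Reactants: 4 methyl (5R)-5-hydroxy-3,3,7-trimethyloct-7-enoate
Product: 5 methyl (5R)-5-[(tert-butyldimethylsilyl)oxy]-3,3,7-trimethyloct-7-enoate
Conditions: TBSOTf, 2,6-lutidine, CH2Cl2, −78 °C
Reagents that add atoms: tert-butyldimethylsilyl trifluoromethanesulfonate CC(C)(C)[Si](C)(C)OS(=O)(=O)C(F)(F)F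
Why: Silylation of the secondary alcohol with a silyl triflate at low temperature should outrun δ-lactonisation onto the methyl ester.

Step 4
Reactants: 5 methyl (5R)-5-[(tert-butyldimethylsilyl)oxy]-3,3,7-trimethyloct-7-enoate
Product: 7 methyl (5R)-5-[(tert-butyldimethylsilyl)oxy]-2,2-dichloro-3,3,7-trimethyloct-7-enoate, via monochloro ester 6 (not isolated)
Conditions: LiN(i-Pr)2 (1.1 equiv), THF, −78 °C, then C2Cl6; second LiN(i-Pr)2 (1.2 equiv), −78 °C, then C2Cl6, −78 → −30 °C
Reagents that add atoms: hexachloroethane ClC(Cl)(Cl)C(Cl)(Cl)Cl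
Why: Two successive ester enolate chlorinations by positive-chlorine transfer; the ester α-carbon is the only acidic site because the ketone is still masked as the methallyl alkene.

Step 5
Reactants: 7 methyl (5R)-5-[(tert-butyldimethylsilyl)oxy]-2,2-dichloro-3,3,7-trimethyloct-7-enoate
Product: 8 methyl (5S)-5-[(tert-butyldimethylsilyl)oxy]-2,2-dichloro-3,3-dimethyl-7-oxooctanoate
Conditions: O3, CH2Cl2/MeOH, −78 °C; then Me2S, −78 °C → rt
Reagents that add atoms: ozone [O-][O+]=O
Why: Ozonolysis with reductive work-up cleaves the 1,1-disubstituted alkene to the methyl ketone while silyl ether and dichloro ester are inert; the descriptor changes from R to S only through the CIP priorities.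

Step 6
Reactants: 8 methyl (5S)-5-[(tert-butyldimethylsilyl)oxy]-2,2-dichloro-3,3-dimethyl-7-oxooctanoate
Product: 10 methyl (1S,4S,6R)-4-[(tert-butyldimethylsilyl)oxy]-2,2,6-trimethyl-7-oxabicyclo[4.1.0]heptane-1-carboxylate, via chlorohydrin 9 (not isolated)
Conditions: SmI2 (2.2 equiv), THF, −78 → −40 °C; then KOt-Bu (1.2 equiv), −40 → 0 °C
Reagents that add atoms: none
Why: Two equivalents of SmI2 should reduce one C–Cl bond of the α,α-dichloro ester to a samarium α-chloro enolate at C6, the only enolate that can form under these non-basic conditions, and this adds to the C5 ketone (6-(enolexo)-exo-trig closure of the carbocycle, forming C5–C6); KOt-Bu then frees the alkoxide of the trivalent-samarium aldolate 9, which displaces the remaining chloride at C6 with inversion (3-exo-tet closure of the oxirane). The closest known reactions are the SmI2 intramolecular Reformatsky cyclisation and the Darzens glycidic ester synthesis in its dichloroacetate (Reformatsky-type) variant. Chelation of samarium between enolate and ketone oxygens places C5–O and the ester cis, hence C5–O and C6–Cl trans-diaxial, which is what the oxirane closure needs and fixes C5 relative to C6. Their sense relative to C3 should follow from a chair transition state with the C3 silyloxy group and the C5 methyl group equatorial, which puts the new C–O bond anti to the silyloxy group and avoids a syn-diaxial clash of the C5 methyl with a C1 methyl group. The step needs reduction of the dichloro ester in preference to the ketone and no β-elimination of the silyloxy group; both are secured by the faster reduction of gem-dichloro esters by SmI2, the low temperature and the absence of base while the ketone is present.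

Step 7
Reactants: 10 methyl (1S,4S,6R)-4-[(tert-butyldimethylsilyl)oxy]-2,2,6-trimethyl-7-oxabicyclo[4.1.0]heptane-1-carboxylate; 11 dimethyl (1-diazo-2-oxopropyl)phosphonate
Product: 13 (1R,4S,6R)-4-[(tert-butyldimethylsilyl)oxy]-1-ethynyl-2,2,6-trimethyl-7-oxabicyclo[4.1.0]heptane, via epoxy aldehyde 12 (not isolated)
Conditions: i-Bu2AlH (1.2 equiv), CH2Cl2, −78 °C; then MeOH, K2CO3, 11, −78 °C → rt
Reagents that add atoms: none
Why: Half-reduction of the hindered glycidic ester to its aluminium hemiacetal, then Ohira–Bestmann (Seyferth–Gilbert) homologation of the non-enolisable aldehyde in the same flask; no stereocentre is touched.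

Step 8
Reactants: 13 (1R,4S,6R)-4-[(tert-butyldimethylsilyl)oxy]-1-ethynyl-2,2,6-trimethyl-7-oxabicyclo[4.1.0]heptane
Product: 14 tributyl{(E)-2-[(1S,4S,6R)-4-[(tert-butyldimethylsilyl)oxy]-2,2,6-trimethyl-7-oxabicyclo[4.1.0]heptan-1-yl]ethenyl}stannane
Conditions: Bu3SnH, PdCl2(PPh3)2 (3 mol%), THF, 0 °C
Reagents that add atoms: tributyltin hydride CCCC[SnH](CCCC)CCCC
Why: Palladium-catalysed syn-hydrostannation; the quaternary propargylic carbon should steer tin to the terminal carbon and give the E-alkenylstannane.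

Step 9
Reactants: 15 propiolic acid
Product: 16 (E)-2,3-dibromoprop-2-enoic acid
Conditions: Br2, CHCl3, 0 °C → rt, dark
Reagents that add atoms: bromine BrBr
Why: Ionic anti addition of bromine to the alkyne gives the E-dibromide, with the β-bromine cis to the carboxyl group.

Step 10
Reactants: 16 (E)-2,3-dibromoprop-2-enoic acid; 17 (E)-3-methylpent-2-en-4-yn-1-ol
Product: 19 (5Z)-3-bromo-5-[(2E)-4-hydroxy-2-methylbut-2-en-1-ylidene]furan-2(5H)-one, via bromoenynoic acid 18 (not isolated)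
Conditions: PdCl2(PPh3)2 (5 mol%), CuI (10 mol%), Et3N, MeCN, rt
Reagents that add atoms: none
Why: Tandem Sonogashira coupling at the more reactive β-bromide with retention, then 5-exo-dig anti-oxymetalation of the alkyne by the cis carboxylate, which sets the Z-alkylidene geometry.

Step 11
Reactants: 19 (5Z)-3-bromo-5-[(2E)-4-hydroxy-2-methylbut-2-en-1-ylidene]furan-2(5H)-one
Product: 20 (2E)-4-[(2Z)-4-bromo-5-oxofuran-2(5H)-ylidene]-3-methylbut-2-enal
Conditions: MnO2, CH2Cl2, rt
Reagents that add atoms: none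
Why: Chemoselective MnO2 oxidation of the primary allylic alcohol to the enal.

Step 12
Reactants: 20 (2E)-4-[(2Z)-4-bromo-5-oxofuran-2(5H)-ylidene]-3-methylbut-2-enal; 21 (triphenylphosphoranylidene)acetaldehyde
Product: 22 (2E,4E)-6-[(2Z)-4-bromo-5-oxofuran-2(5H)-ylidene]-5-methylhexa-2,4-dienal
Conditions: 21 (1.1 equiv), PhMe, 60 °C
Reagents that add atoms: none
Why: Wittig two-carbon homologation with a stabilised formyl ylide, which should be E-selective.

Step 13
Reactants: 23 (4R,6R)-4-hydroxy-2,2,6-trimethylcyclohexan-1-one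
Product: 24 (4R,6R)-4-[(tert-butyldimethylsilyl)oxy]-2,2,6-trimethylcyclohexan-1-one
Conditions: TBSCl, imidazole, DMF, rt
Reagents that add atoms: tert-butyldimethylsilyl chloride CC(C)(C)[Si](C)(C)Cl
Why: Standard silylation of the secondary alcohol.

Step 14
Reactants: 24 (4R,6R)-4-[(tert-butyldimethylsilyl)oxy]-2,2,6-trimethylcyclohexan-1-one
Product: 25 (4R)-4-[(tert-butyldimethylsilyl)oxy]-2,6,6-trimethylcyclohex-1-en-1-yl trifluoromethanesulfonate
Conditions: LiN(i-Pr)2, THF, −78 °C; then PhNTf2, −78 → 0 °C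
Reagents that add atoms: N-phenylbis(trifluoromethanesulfonimide) O=S(=O)(N(c1ccccc1)S(=O)(=O)C(F)(F)F)C(F)(F)F
Why: Enolate O-triflation; the ketone can enolise only toward the methyl-bearing carbon, so the tetrasubstituted enol triflate results and that stereocentre is erased by design.

Step 15
Reactants: 25 (4R)-4-[(tert-butyldimethylsilyl)oxy]-2,6,6-trimethylcyclohex-1-en-1-yl trifluoromethanesulfonate; 17 (E)-3-methylpent-2-en-4-yn-1-ol
Product: 26 (2E)-5-[(4R)-4-[(tert-butyldimethylsilyl)oxy]-2,6,6-trimethylcyclohex-1-en-1-yl]-3-methylpent-2-en-4-yn-1-ol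
Conditions: Pd(PPh3)4 (5 mol%), CuI (10 mol%), i-Pr2NH, DMF, rt
Reagents that add atoms: none
Why: Sonogashira coupling of the enol triflate with the terminal alkyne; the alkene geometry of 17 is retained.

Step 16
Reactants: 26 (2E)-5-[(4R)-4-[(tert-butyldimethylsilyl)oxy]-2,6,6-trimethylcyclohex-1-en-1-yl]-3-methylpent-2-en-4-yn-1-ol
Product: 27 2-{[(2E)-5-[(4R)-4-[(tert-butyldimethylsilyl)oxy]-2,6,6-trimethylcyclohex-1-en-1-yl]-3-methylpent-2-en-4-yn-1-yl]sulfanyl}-1,3-benzothiazole
Conditions: 2-mercaptobenzothiazole, PPh3, DIAD, THF, 0 °C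
Reagents that add atoms: 2-mercaptobenzothiazole Sc1nc2ccccc2s1
Why: Mitsunobu thioetherification of the primary allylic alcohol by direct (SN2) displacement.

Step 17
Reactants: 27 2-{[(2E)-5-[(4R)-4-[(tert-butyldimethylsilyl)oxy]-2,6,6-trimethylcyclohex-1-en-1-yl]-3-methylpent-2-en-4-yn-1-yl]sulfanyl}-1,3-benzothiazole
Product: 28 2-{[(2E)-5-[(4R)-4-[(tert-butyldimethylsilyl)oxy]-2,6,6-trimethylcyclohex-1-en-1-yl]-3-methylpent-2-en-4-yn-1-yl]sulfonyl}-1,3-benzothiazole
Conditions: (NH4)6Mo7O24·4H2O (10 mol%), 30% H2O2, EtOH, 0 °C → rt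
Reagents that add atoms: hydrogen peroxide OO
Why: Molybdate-catalysed peroxide oxidation of sulfide to sulfone, which should be selective over the alkenes and the alkyne.

Step 18
Reactants: 14 tributyl{(E)-2-[(1S,4S,6R)-4-[(tert-butyldimethylsilyl)oxy]-2,2,6-trimethyl-7-oxabicyclo[4.1.0]heptan-1-yl]ethenyl}stannane; 22 (2E,4E)-6-[(2Z)-4-bromo-5-oxofuran-2(5H)-ylidene]-5-methylhexa-2,4-dienal
Product: 29 (2E,4E)-6-[(2Z)-4-{(E)-2-[(1S,4S,6R)-4-[(tert-butyldimethylsilyl)oxy]-2,2,6-trimethyl-7-oxabicyclo[4.1.0]heptan-1-yl]ethenyl}-5-oxofuran-2(5H)-ylidene]-5-methylhexa-2,4-dienal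
Conditions: Pd2(dba)3 (5 mol%), AsPh3 (40 mol%), NMP, rt → 40 °C, dark
Reagents that add atoms: none
Why: Stille coupling of the α-bromobutenolide with the alkenylstannane with retention of both alkene geometries; the AsPh3 ligand keeps the temperature low for the vinyl oxirane.

Step 19
Reactants: 28 2-{[(2E)-5-[(4R)-4-[(tert-butyldimethylsilyl)oxy]-2,6,6-trimethylcyclohex-1-en-1-yl]-3-methylpent-2-en-4-yn-1-yl]sulfonyl}-1,3-benzothiazole; 29 (2E,4E)-6-[(2Z)-4-{(E)-2-[(1S,4S,6R)-4-[(tert-butyldimethylsilyl)oxy]-2,2,6-trimethyl-7-oxabicyclo[4.1.0]heptan-1-yl]ethenyl}-5-oxofuran-2(5H)-ylidene]-5-methylhexa-2,4-dienal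
Product: 31 3,3′-bis-O-(tert-butyldimethylsilyl)pyrrhoxanthin (all-E chain and Z-alkylidene butenolide), via Z-isomer 30 (not isolated)
Conditions: NaN(SiMe3)2, THF, −78 °C, 28 then 29; then PhH, rt, dark, 2–3 d
Reagents that add atoms: none
Why: Julia–Kocienski olefination (addition, Smiles rearrangement, loss of SO2 and benzothiazolone); the Z-isomer expected at the new disubstituted double bond should equilibrate to the all-E polyene on standing.

Step 20
Reactants: 31 3,3′-bis-O-(tert-butyldimethylsilyl)pyrrhoxanthin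
Product: 32 pyrrhoxanthin (CNP0180336.1)
Conditions: Bu4NF, AcOH (1:1), THF, 0 °C → rt
Reagents that add atoms: none
Why: Fluoride cleavage of both silyl ethers, buffered with acetic acid to spare the ylidenebutenolide and the 5,6-epoxide.

Compound list
1 | methyl 3,3-dimethylpent-4-enoate | C=CC(C)(C)CC(=O)OC | starting material
2 | methyl 3,3-dimethyl-5-oxopentanoate | O=CCC(C)(C)CC(=O)OC | intermediate
3 | tributyl(2-methylallyl)stannane | C=C(C)C[Sn](CCCC)(CCCC)CCCC | starting material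
4 | methyl (5R)-5-hydroxy-3,3,7-trimethyloct-7-enoate | C=C(C)C[C@@H](O)CC(C)(C)CC(=O)OC | intermediate
5 | methyl (5R)-5-[(tert-butyldimethylsilyl)oxy]-3,3,7-trimethyloct-7-enoate | C=C(C)C[C@@H](O[Si](C)(C)C(C)(C)C)CC(C)(C)CC(=O)OC | intermediate
6 | methyl (5R)-5-[(tert-butyldimethylsilyl)oxy]-2-chloro-3,3,7-trimethyloct-7-enoate (C2 epimers, not isolated) | C=C(C)C[C@@H](O[Si](C)(C)C(C)(C)C)CC(C)(C)C(Cl)C(=O)OC | intermediate
7 | methyl (5R)-5-[(tert-butyldimethylsilyl)oxy]-2,2-dichloro-3,3,7-trimethyloct-7-enoate | C=C(C)C[C@@H](O[Si](C)(C)C(C)(C)C)CC(C)(C)C(Cl)(Cl)C(=O)OC | intermediate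
8 | methyl (5S)-5-[(tert-butyldimethylsilyl)oxy]-2,2-dichloro-3,3-dimethyl-7-oxooctanoate | CC(=O)C[C@@H](O[Si](C)(C)C(C)(C)C)CC(C)(C)C(Cl)(Cl)C(=O)OC | intermediate
9 | methyl (1R,2R,4S)-4-[(tert-butyldimethylsilyl)oxy]-1-chloro-2-hydroxy-2,6,6-trimethylcyclohexane-1-carboxylate (OH and Cl trans; formed as its samarium alkoxide, not isolated) | COC(=O)[C@]1(Cl)[C@](C)(O)C[C@@H](O[Si](C)(C)C(C)(C)C)CC1(C)C | intermediate
10 | methyl (1S,4S,6R)-4-[(tert-butyldimethylsilyl)oxy]-2,2,6-trimethyl-7-oxabicyclo[4.1.0]heptane-1-carboxylate | COC(=O)[C@@]12O[C@]1(C)C[C@@H](O[Si](C)(C)C(C)(C)C)CC2(C)C | intermediate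
11 | dimethyl (1-diazo-2-oxopropyl)phosphonate | CC(=O)C(=[N+]=[N-])P(=O)(OC)OC | starting material
12 | (1S,4S,6R)-4-[(tert-butyldimethylsilyl)oxy]-2,2,6-trimethyl-7-oxabicyclo[4.1.0]heptane-1-carbaldehyde (not isolated) | O=C[C@@]12O[C@]1(C)C[C@@H](O[Si](C)(C)C(C)(C)C)CC2(C)C | intermediate
13 | (1R,4S,6R)-4-[(tert-butyldimethylsilyl)oxy]-1-ethynyl-2,2,6-trimethyl-7-oxabicyclo[4.1.0]heptane | C#C[C@@]12O[C@]1(C)C[C@@H](O[Si](C)(C)C(C)(C)C)CC2(C)C | intermediate
14 | tributyl{(E)-2-[(1S,4S,6R)-4-[(tert-butyldimethylsilyl)oxy]-2,2,6-trimethyl-7-oxabicyclo[4.1.0]heptan-1-yl]ethenyl}stannane | CCCC[Sn](CCCC)(CCCC)/C=C/[C@@]12O[C@]1(C)C[C@@H](O[Si](C)(C)C(C)(C)C)CC2(C)C | intermediate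
15 | propiolic acid | C#CC(=O)O | starting material
16 | (E)-2,3-dibromoprop-2-enoic acid | Br/C=C(/Br)C(=O)O | intermediate
17 | (E)-3-methylpent-2-en-4-yn-1-ol | C#C/C(C)=C/CO | starting material
18 | (2E,6E)-2-bromo-8-hydroxy-6-methylocta-2,6-dien-4-ynoic acid (carboxyl and alkynyl cis, not isolated) | OC(=O)/C(Br)=C\C#C/C(C)=C/CO | intermediate
19 | (5Z)-3-bromo-5-[(2E)-4-hydroxy-2-methylbut-2-en-1-ylidene]furan-2(5H)-one | OC/C=C(C)/C=C1C=C(Br)C(=O)O/1 | intermediate
20 | (2E)-4-[(2Z)-4-bromo-5-oxofuran-2(5H)-ylidene]-3-methylbut-2-enal | O=C/C=C(C)/C=C1C=C(Br)C(=O)O/1 | intermediate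
21 | (triphenylphosphoranylidene)acetaldehyde | O=CC=P(c1ccccc1)(c1ccccc1)c1ccccc1 | starting material
22 | (2E,4E)-6-[(2Z)-4-bromo-5-oxofuran-2(5H)-ylidene]-5-methylhexa-2,4-dienal | O=C/C=C/C=C(C)/C=C1C=C(Br)C(=O)O/1 | intermediate
23 | (4R,6R)-4-hydroxy-2,2,6-trimethylcyclohexan-1-one (actinol) | CC1(C)C[C@H](O)C[C@@H](C)C1=O | starting material
24 | (4R,6R)-4-[(tert-butyldimethylsilyl)oxy]-2,2,6-trimethylcyclohexan-1-one | CC1(C)C[C@H](O[Si](C)(C)C(C)(C)C)C[C@@H](C)C1=O | intermediate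
25 | (4R)-4-[(tert-butyldimethylsilyl)oxy]-2,6,6-trimethylcyclohex-1-en-1-yl trifluoromethanesulfonate | CC1=C(OS(=O)(=O)C(F)(F)F)C(C)(C)C[C@H](O[Si](C)(C)C(C)(C)C)C1 | intermediate
26 | (2E)-5-[(4R)-4-[(tert-butyldimethylsilyl)oxy]-2,6,6-trimethylcyclohex-1-en-1-yl]-3-methylpent-2-en-4-yn-1-ol | CC1=C(C#C/C(C)=C/CO)C(C)(C)C[C@H](O[Si](C)(C)C(C)(C)C)C1 | intermediate
27 | 2-{[(2E)-5-[(4R)-4-[(tert-butyldimethylsilyl)oxy]-2,6,6-trimethylcyclohex-1-en-1-yl]-3-methylpent-2-en-4-yn-1-yl]sulfanyl}-1,3-benzothiazole | CC1=C(C#C/C(C)=C/CSc2nc3ccccc3s2)C(C)(C)C[C@H](O[Si](C)(C)C(C)(C)C)C1 | intermediate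
28 | 2-{[(2E)-5-[(4R)-4-[(tert-butyldimethylsilyl)oxy]-2,6,6-trimethylcyclohex-1-en-1-yl]-3-methylpent-2-en-4-yn-1-yl]sulfonyl}-1,3-benzothiazole | CC1=C(C#C/C(C)=C/CS(=O)(=O)c2nc3ccccc3s2)C(C)(C)C[C@H](O[Si](C)(C)C(C)(C)C)C1 | intermediate
29 | (2E,4E)-6-[(2Z)-4-{(E)-2-[(1S,4S,6R)-4-[(tert-butyldimethylsilyl)oxy]-2,2,6-trimethyl-7-oxabicyclo[4.1.0]heptan-1-yl]ethenyl}-5-oxofuran-2(5H)-ylidene]-5-methylhexa-2,4-dienal | O=C/C=C/C=C(C)/C=C1C=C(/C=C/[C@@]23O[C@]2(C)C[C@@H](O[Si](C)(C)C(C)(C)C)CC3(C)C)C(=O)O/1 | intermediate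
30 | isomer of 31 with Z geometry at the CH=CH bond formed in step 19, otherwise identical (not isolated) | CC1=C(C#C\C(C)=C\C=C/C=C/C=C(C)/C=C2C=C(/C=C/[C@@]34O[C@]3(C)C[C@@H](O[Si](C)(C)C(C)(C)C)CC4(C)C)C(=O)O/2)C(C)(C)C[C@H](O[Si](C)(C)C(C)(C)C)C1 | intermediate
31 | 3,3′-bis-O-(tert-butyldimethylsilyl)pyrrhoxanthin (all-E chain, Z-alkylidene butenolide) | CC1=C(C#C/C(C)=C/C=C/C=C/C=C(C)/C=C2C=C(/C=C/[C@@]34O[C@]3(C)C[C@@H](O[Si](C)(C)C(C)(C)C)CC4(C)C)C(=O)O/2)C(C)(C)C[C@H](O[Si](C)(C)C(C)(C)C)C1 | intermediate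
32 | pyrrhoxanthin (CNP0180336.1) | CC1=C(C#C/C(C)=C/C=C/C=C/C=C(C)/C=C2C=C(/C=C/[C@@]34O[C@]3(C)C[C@@H](O)CC4(C)C)C(=O)O/2)C(C)(C)C[C@H](O)C1 | target

Total step count: 20. Longest linear sequence: 11 steps (steps 1–8, then 18, 19 and 20).

Steps most likely to fail

Step 6. After the carbon–carbon bond has formed, the congested samarium aldolate may revert by retro-aldol cleavage, or lose its second chlorine reductively, faster than it closes the oxirane. The fallback sets out from 8 and keeps the same ring closure but makes the epoxide separately. An excess of SmI2 (4.5 equiv, THF, −78 °C → rt) should carry the Reformatsky cyclisation through to reductive 1,2-elimination of the chlorohydrin, giving the cyclohexene ester methyl (4R)-4-[(tert-butyldimethylsilyl)oxy]-2,6,6-trimethylcyclohex-1-ene-1-carboxylate F1. Reduction with i-Bu2AlH (CH2Cl2, −78 °C) should give the allylic alcohol [(4R)-4-[(tert-butyldimethylsilyl)oxy]-2,6,6-trimethylcyclohex-1-en-1-yl]methanol F2. Sharpless epoxidation (Ti(Oi-Pr)4, D-(−)-diethyl tartrate, t-BuOOH, 4 Å MS, CH2Cl2, −20 °C) should deliver oxygen anti to the silyloxy group and give the epoxy alcohol [(1R,4S,6R)-4-[(tert-butyldimethylsilyl)oxy]-2,2,6-trimethyl-7-oxabicyclo[4.1.0]heptan-1-yl]methanol F3. Dess–Martin oxidation then comes back to the route at aldehyde 12, which is taken on with the Ohira–Bestmann half of step 7.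

Step 8. Zerovalent palladium may ionise the propargylic oxirane (SN2′ opening to an allenyl species), or tin may be delivered to the internal alkyne carbon. The fallback sets out from 13 and replaces tin by boron: hydroboration with pinacolborane under Cp2Zr(H)Cl catalysis (5 mol%, Et3N 10 mol%, 60 °C) should give the E-alkenylboronate 2-{(E)-2-[(1S,4S,6R)-4-[(tert-butyldimethylsilyl)oxy]-2,2,6-trimethyl-7-oxabicyclo[4.1.0]heptan-1-yl]ethenyl}-4,4,5,5-tetramethyl-1,3,2-dioxaborolane F4. Suzuki–Miyaura coupling of F4 with 22 (Pd(PPh3)4, Tl2CO3, THF/H2O, rt) comes back to the route at 29.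

Step 19. The metalated allylic benzothiazolyl sulfone may self-condense, the butenolide dienal may degrade under base before addition, or equilibration of the new double bond may stay incomplete. The fallback sets out from 26 and uses a phosphorus ylide instead: Appel bromination (CBr4, PPh3, CH2Cl2, 0 °C) should give the allylic bromide (4R)-1-[(3E)-5-bromo-3-methylpent-3-en-1-yn-1-yl]-4-[(tert-butyldimethylsilyl)oxy]-2,6,6-trimethylcyclohex-1-ene F5. PPh3 (PhMe, rt) should convert it to the phosphonium salt {(2E)-5-[(4R)-4-[(tert-butyldimethylsilyl)oxy]-2,6,6-trimethylcyclohex-1-en-1-yl]-3-methylpent-2-en-4-yn-1-yl}triphenylphosphonium bromide F6. Wittig olefination of 29 with the ylide of F6 (NaN(SiMe3)2, THF, −78 °C), followed by the same equilibration in benzene, comes back to the route at 31.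

Further compounds
F1 | step 6 | methyl (4R)-4-[(tert-butyldimethylsilyl)oxy]-2,6,6-trimethylcyclohex-1-ene-1-carboxylate | COC(=O)C1=C(C)C[C@@H](O[Si](C)(C)C(C)(C)C)CC1(C)C
F2 | step 6 | [(4R)-4-[(tert-butyldimethylsilyl)oxy]-2,6,6-trimethylcyclohex-1-en-1-yl]methanol | OCC1=C(C)C[C@@H](O[Si](C)(C)C(C)(C)C)CC1(C)C
F3 | step 6 | [(1R,4S,6R)-4-[(tert-butyldimethylsilyl)oxy]-2,2,6-trimethyl-7-oxabicyclo[4.1.0]heptan-1-yl]methanol | OC[C@@]12O[C@]1(C)C[C@@H](O[Si](C)(C)C(C)(C)C)CC2(C)C
F4 | step 8 | 2-{(E)-2-[(1S,4S,6R)-4-[(tert-butyldimethylsilyl)oxy]-2,2,6-trimethyl-7-oxabicyclo[4.1.0]heptan-1-yl]ethenyl}-4,4,5,5-tetramethyl-1,3,2-dioxaborolane | CC1(C)OB(/C=C/[C@@]23O[C@]2(C)C[C@@H](O[Si](C)(C)C(C)(C)C)CC3(C)C)OC1(C)C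
F5 | step 19 | (4R)-1-[(3E)-5-bromo-3-methylpent-3-en-1-yn-1-yl]-4-[(tert-butyldimethylsilyl)oxy]-2,6,6-trimethylcyclohex-1-ene | CC1=C(C#C/C(C)=C/CBr)C(C)(C)C[C@H](O[Si](C)(C)C(C)(C)C)C1
F6 | step 19 | {(2E)-5-[(4R)-4-[(tert-butyldimethylsilyl)oxy]-2,6,6-trimethylcyclohex-1-en-1-yl]-3-methylpent-2-en-4-yn-1-yl}triphenylphosphonium bromide | CC1=C(C#C/C(C)=C/C[P+](c2ccccc2)(c2ccccc2)c2ccccc2)C(C)(C)C[C@H](O[Si](C)(C)C(C)(C)C)C1.[Br-]
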